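The reagent's decomposition gained far more from heat than the wanted step did: between the coldest flask, theta, and the hottest, beta, it sped up by a factor of 17000 against 140. So I turned the question round and asked what would have to be true for beta to lose.

all flasks: left-handed substrate 20 mM; reagent 60.0 mM; free catalyst 0.26 mM; impurity 0.14 mM; right-handed substrate 20 mM; time 15 h
- theta: temperature 60 °C
- beta: temperature 150 °C
- delta: temperature 120 °C
- eta: temperature 90 °C

    reagent + free catalyst + left-handed substrate → free catalyst + left-handed product (k1 = 1.8 M⁻² s⁻¹, Ea1 = 64.0 kJ mol⁻¹)
    reagent + free catalyst + right-handed substrate → free catalyst + right-handed product (k2 = 0.0094 M⁻² s⁻¹, Ea2 = 55.0 kJ mol⁻¹)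
    free catalyst + impurity → spent catalyst (k3 = 120 M⁻¹ s⁻¹, Ea3 = 44.0 kJ mol⁻¹)
    reagent → decomposition product (k4 = 6.1 × 10⁻⁸ s⁻¹, Ea4 = 127 kJ mol⁻¹)
    (constants at 90 °C)

- free catalyst is single-handed; left-handed substrate and right-handed substrate are mirror images of each other, charged as a racemate, each of them at the stated concentration
- the constants hold at 90 °C; other temperatures follow from the activation energies

- the best flask by amount of left-handed product, in percent of the left-handed substrate and right-handed substrate together charged; "all alike" if 1.5 percentage points covers them all (theta / beta / delta / eta / all alike)
- amount of left-handed product at the end, in percent of the left-handed substrate and right-handed substrate together charged, theta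
- amount of left-handed product at the end, in percent of the left-handed substrate and right-handed substrate together charged, beta
- amount of left-handed product at the end, in percent of the left-handed substrate and right-handed substrate together charged, delta
- amount of left-handed product at the end, in percent of the left-handed substrate and right-handed substrate together charged, eta

I began with the catalyst. Each impurity takes one free catalyst, and even in theta, the coldest flask, I reckoned the impurity's lifetime against the charged catalyst at about 1.98 min, far shorter than the run. I therefore took 0.120 mM as working catalyst from the start. With reagent held near its charge, the left-handed substrate then decays pseudo-first-order, so I counted lifetimes. That count, N, came to 0.104 in theta: the first step's constant at the flask's temperature, times reagent charge, working catalyst and time, which is the number of lifetimes of the left-handed substrate in the run. A share e^−N of that substrate stays, and the left-handed product can reach half of the total charge.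

Eta counted 0.700 and delta 3.53. For beta to lose to delta, beta's count had to fall below delta's. In beta the reagent's own lifetime came to 11.7 h, longer than the 1.06 h of the left-handed substrate at the full reagent charge. Averaging the decaying reagent over the run left beta 7.97 lifetimes, 2.26 times delta's count, so on my reckoning beta stood clear of that reversal. My counts ignore the reagent the substrate itself uses, up to 33.3 % of the charge, so they run high. They gave 4.93 % for theta, 50.0 % for beta, 48.5 % for delta and 25.2 % for eta, and my pick was beta.

The forecast also named beta, with 4.9 % for theta, 49.8 % for beta, 46.3 % for delta and 23.5 % for eta, starting from “Poisoning is over within about a minute”. For eta it stood lower than my figure, and for delta too.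

The simulation named beta, with 4.87 % in theta, 49.8 % in beta, 46.3 % in delta and 23.5 % in eta, each inside the forecast's range. Theta kept 90 % of its left-handed substrate, and e^−N was 90.1 %. The neighbour was theta with 1.0 mM of free catalyst. Scaling the count to its working catalyst gave 0.744, hence 47.5 % of that substrate remaining and 26.2 % as product. The neighbour flask kept 51 % of that substrate, with reagent at 83 % of its charge, and its left-handed product reached 24.5 %.

The rate constants are those of an exercise; the result is computed.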